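## Retrosynthetic overview

1. Target 19 ⇐ silyl ether 18 ⇐ macrocyclic α-hydroxy ketone 17. The furanone (and the 9-membered oxacycle) is made last by O-cyclisation onto the ring alkyne with a 1,2-shift of the C14 methyl from C1 to C10.
2. 17 ⇐ seco aldehyde 13. An intramolecular allylchromium addition (C6–C7) closes the 10-membered carbocycle, the γ-lactone forms in the same flask, and the C8 isobutyrate is added afterwards.
3. 13 ⇐ methyl ketone 6 + bromo enal 11 by a boron aldol reaction (C8–C9), then selective oxidation at C6.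
4. 6 ⇐ enyne 4 + butane-2,3-dione by a new enantioselective alkynylation (C1–C2; this stereocentre is later relayed to C10). 4 comes from a butynediol mono-silyl ether; 11 from methyl acrylate and glyoxal mono-acetal.
5. Ring order: 10-membered carbocycle → γ-lactone → furanone.

Assumption: 1 is bought as the mono-TBS ether (otherwise one extra mono-silylation of but-2-yne-1,4-diol); atom labels C1–C15 are the germacrane labels of the target (C1 ketone, C2=C3, C4=C5, C6 lactone carbinol, C8 ester carbinol, C10 quaternary, C11=C13, C12 lactone C=O, C14 methyl, C15 CH2O).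

## Route

Step 1
Reactants: 1 4-(tert-butyldimethylsilyloxy)but-2-yn-1-ol
Product: 2 (2Z)-4-(tert-butyldimethylsilyloxy)-3-iodobut-2-en-1-ol
Conditions: NaAlH2(OCH2CH2OMe)2, THF, 0 °C; then I2, −78 °C
Reagents that add atoms: iodine II
Why: Hydroxyl-directed anti hydroalumination puts aluminium on the carbon remote from the free OH, and iodinolysis with retention gives the Z-iodide (I on C4, free OH on C6).

Step 2
Reactants: 2 (2Z)-4-(tert-butyldimethylsilyloxy)-3-iodobut-2-en-1-ol; 3 ethynylmagnesium bromide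
Product: 4 (2E)-3-[(tert-butyldimethylsilyloxy)methyl]pent-2-en-4-yn-1-ol
Conditions: 3 (3 equiv), ZnBr2, THF, 0 °C; then 2, Pd(PPh3)4 (5 mol %), 23 °C
Reagents that add atoms: none
Why: Negishi coupling of the alkenyl iodide with ethynylzinc bromide gives the terminal enyne with retention of olefin geometry (C3–C4 bond); excess organozinc covers the free OH.

Step 3
Reactants: 4 (2E)-3-[(tert-butyldimethylsilyloxy)methyl]pent-2-en-4-yn-1-ol; 5 butane-2,3-dione
Product: 6 (3S,6E)-6-[(tert-butyldimethylsilyloxy)methyl]-3,8-dihydroxy-3-methyloct-6-en-4-yn-2-one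
Conditions: Me2Zn (3 equiv), (S,S)-ProPhenol (20 mol %), Ph3PO (40 mol %), toluene, 0 °C; then 5 (3 equiv, slow addition), 0 → 23 °C
Reagents that add atoms: none
Why: Proposed new method: enantioselective mono-alkynylation of a symmetrical dialkyl 1,2-diketone; butane-2,3-dione is as electrophilic as an α-keto ester and can bridge the two zinc centres of the ProPhenol complex through both carbonyl oxygens, so the zinc-bound alkynyl is delivered to one enantiotopic carbonyl face (sets C1 as S), and the hindered tertiary zinc alkoxide resists a second addition; closest known reaction type is the zinc–ProPhenol (or Zn(OTf)2/amino alcohol) alkynylation of aldehydes and α-keto esters.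

Step 4
Reactants: 7 methyl acrylate; 8 2,2-dimethoxyacetaldehyde
Product: 9 methyl 3-hydroxy-4,4-dimethoxy-2-methylidenebutanoate (racemic)
Conditions: DABCO (0.5 equiv), dioxane/H2O, 23 °C
Reagents that add atoms: none
Why: Morita–Baylis–Hillman reaction of an activated aldehyde; the carbinol stereocentre is removed in the next step.

Step 5
Reactants: 9 methyl 3-hydroxy-4,4-dimethoxy-2-methylidenebutanoate
Product: 11 methyl (2Z)-2-(bromomethyl)-4-oxobut-2-enoate, via bromo acetal 10 (not isolated)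
Conditions: NBS, Me2S, CH2Cl2, 0 °C; then CF3CO2H/H2O, 0 °C
Reagents that add atoms: N-bromosuccinimide O=C1CCC(=O)N1Br; water O
Why: Corey–Kim-type bromination of the Baylis–Hillman alcohol with allylic transposition (SN2′) gives the favoured Z-bromide, and aqueous acid then unmasks the aldehyde (C8).

Step 6
Reactants: 6 (3S,6E)-6-[(tert-butyldimethylsilyloxy)methyl]-3,8-dihydroxy-3-methyloct-6-en-4-yn-2-one; 11 methyl (2Z)-2-(bromomethyl)-4-oxobut-2-enoate
Product: 12 methyl (2Z,4R,7S,10E)-2-(bromomethyl)-10-[(tert-butyldimethylsilyloxy)methyl]-4,7,12-trihydroxy-7-methyl-6-oxododeca-2,10-dien-8-ynoate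
Conditions: the appropriate enantiomer of Ipc2BCl (3.3 equiv), Et3N, Et2O, −78 → 0 °C; 11, −78 → −20 °C; then MeOH, pH 7 buffer, H2O2, 0 °C
Reagents that add atoms: none
Why: Reagent-controlled boron aldol reaction (Paterson type) at the only enolisable position (C9; C1 is quaternary), with the hydroxyls carried as borinates; the reagent enantiomer is the one that directs Re-face attack on the enal (8R; the sense must be confirmed), and the minor C8 epimer is a separable diastereomer.

Step 7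
Reactants: 12 methyl (2Z,4R,7S,10E)-2-(bromomethyl)-10-[(tert-butyldimethylsilyloxy)methyl]-4,7,12-trihydroxy-7-methyl-6-oxododeca-2,10-dien-8-ynoate
Product: 13 methyl (2Z,4R,7S,10E)-2-(bromomethyl)-10-[(tert-butyldimethylsilyloxy)methyl]-4,7-dihydroxy-7-methyl-6,12-dioxododeca-2,10-dien-8-ynoate
Conditions: TEMPO (10 mol %), PhI(OAc)2, CH2Cl2, 23 °C
Reagents that add atoms: none
Why: Oxoammonium oxidation takes the primary allylic alcohol (C6) much faster than the secondary C8–OH and leaves the tertiary one; the enal geometry (CHO cis to the small alkynyl group) is the stable one.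

Step 8
Reactants: 13 methyl (2Z,4R,7S,10E)-2-(bromomethyl)-10-[(tert-butyldimethylsilyloxy)methyl]-4,7-dihydroxy-7-methyl-6,12-dioxododeca-2,10-dien-8-ynoate
Product: 15 (1S,4E,6R,7R,8R)-15-(tert-butyldimethylsilyloxy)-1,8-dihydroxy-10-oxo-14(10→1)-abeo-germacra-4,11(13)-dien-2-yn-6,12-olide (C1 = C(OH)CH3; C2≡C3; C10 = C=O), via macrocyclic hydroxy ester 14 (not isolated)
Conditions: CrCl2 (10 equiv), THF, 2 mM, syringe-pump addition, 23 → 40 °C
Reagents that add atoms: none
Why: Nozaki–Hiyama-type intramolecular allylchromium addition to the enal is aldehyde-selective and forms C6–C7; a chair transition state should give the anti adduct (6R, trans-lactone), and attack anti to C9 with H8 eclipsing the enoate (allylic strain, OH bound to chromium) should set 7R from 8R; the C6 chromium alkoxide then lactonises onto the methyl ester. The C8–OH is left free here to avoid reductive 1,4-elimination of a γ-acyloxy allylic bromide.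

Step 9
Reactants: 15 (1S,4E,6R,7R,8R)-15-(tert-butyldimethylsilyloxy)-1,8-dihydroxy-10-oxo-14(10→1)-abeo-germacra-4,11(13)-dien-2-yn-6,12-olide; 16 2-methylpropanoyl chloride
Product: 17 (1S,4E,6R,7R,8R)-15-(tert-butyldimethylsilyloxy)-1-hydroxy-8-(2-methylpropanoyloxy)-10-oxo-14(10→1)-abeo-germacra-4,11(13)-dien-2-yn-6,12-olide
Conditions: pyridine, DMAP (cat.), CH2Cl2, 0 °C
Reagents that add atoms: none
Why: DMAP-catalysed acylation of the only secondary hydroxyl; the tertiary propargylic C1–OH does not react at 0 °C, and acylating before step 10 prevents the C8–OH from competing for the activated alkyne.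

Step 10
Reactants: 17 (1S,4E,6R,7R,8R)-15-(tert-butyldimethylsilyloxy)-1-hydroxy-8-(2-methylpropanoyloxy)-10-oxo-14(10→1)-abeo-germacra-4,11(13)-dien-2-yn-6,12-olide
Product: 18 (4Z,6R,7R,8R,10S)-15-(tert-butyldimethylsilyloxy)-8-(2-methylpropanoyloxy)-1-oxo-3,10-epoxygermacra-2,4,11(13)-trien-6,12-olide
Conditions: AuCl3 (5 mol %), CH2Cl2, 35 °C
Reagents that add atoms: none
Why: Gold-catalysed cycloisomerisation/1,2-migration of a 2-hydroxy-2-alkynyl ketone, here transannular: the C10 carbonyl oxygen attacks C3 of the strained ring alkyne (5-endo-dig), and a cationic α-ketol-type 1,2-shift moves the C14 methyl from C1 to C10 while C1 becomes the ketone; the shift is suprafacial, so 1S is relayed to 10S.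

Step 11
Reactants: 18 (4Z,6R,7R,8R,10S)-15-(tert-butyldimethylsilyloxy)-8-(2-methylpropanoyloxy)-1-oxo-3,10-epoxygermacra-2,4,11(13)-trien-6,12-olide
Product: 19 (4Z,6R,7R,8R,10S)-15-hydroxy-8-(2-methylpropanoyloxy)-1-oxo-3,10-epoxygermacra-2,4,11(13)-trien-6,12-olide (target)
Conditions: HF·pyridine, pyridine/THF, 0 → 23 °C
Reagents that add atoms: none
Why: Buffered fluoride desilylation of the primary TBS ether leaves the ester, the α-methylene lactone and the furanone untouched; no stereocentre is affected.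

## Compound list

1 | 4-(tert-butyldimethylsilyloxy)but-2-yn-1-ol | OCC#CCO[Si](C)(C)C(C)(C)C | starting material
2 | (2Z)-4-(tert-butyldimethylsilyloxy)-3-iodobut-2-en-1-ol | OC/C=C(\I)CO[Si](C)(C)C(C)(C)C | intermediate
3 | ethynylmagnesium bromide | C#C[Mg]Br | starting material
4 | (2E)-3-[(tert-butyldimethylsilyloxy)methyl]pent-2-en-4-yn-1-ol | OC/C=C(\C#C)CO[Si](C)(C)C(C)(C)C | intermediate
5 | butane-2,3-dione | CC(=O)C(C)=O | starting material
6 | (3S,6E)-6-[(tert-butyldimethylsilyloxy)methyl]-3,8-dihydroxy-3-methyloct-6-en-4-yn-2-one | CC(=O)[C@@](C)(O)C#C/C(CO[Si](C)(C)C(C)(C)C)=C\CO | intermediate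
7 | methyl acrylate | C=CC(=O)OC | starting material
8 | 2,2-dimethoxyacetaldehyde | COC(OC)C=O | starting material
9 | methyl 3-hydroxy-4,4-dimethoxy-2-methylidenebutanoate (racemic) | COC(OC)C(O)C(=C)C(=O)OC | intermediate
10 | methyl (2Z)-2-(bromomethyl)-4,4-dimethoxybut-2-enoate (bromo acetal) | COC(OC)/C=C(\CBr)C(=O)OC | intermediate
11 | methyl (2Z)-2-(bromomethyl)-4-oxobut-2-enoate | O=C/C=C(\CBr)C(=O)OC | intermediate
12 | methyl (2Z,4R,7S,10E)-2-(bromomethyl)-10-[(tert-butyldimethylsilyloxy)methyl]-4,7,12-trihydroxy-7-methyl-6-oxododeca-2,10-dien-8-ynoate | COC(=O)/C(CBr)=C/[C@H](O)CC(=O)[C@@](C)(O)C#C/C(CO[Si](C)(C)C(C)(C)C)=C\CO | intermediate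
13 | methyl (2Z,4R,7S,10E)-2-(bromomethyl)-10-[(tert-butyldimethylsilyloxy)methyl]-4,7-dihydroxy-7-methyl-6,12-dioxododeca-2,10-dien-8-ynoate | COC(=O)/C(CBr)=C/[C@H](O)CC(=O)[C@@](C)(O)C#C/C(CO[Si](C)(C)C(C)(C)C)=C\C=O | intermediate
14 | methyl 2-[(1R,2R,3E,7S,10R)-4-[(tert-butyldimethylsilyloxy)methyl]-2,7,10-trihydroxy-7-methyl-8-oxocyclodec-3-en-5-yn-1-yl]prop-2-enoate (macrocyclic hydroxy ester) | COC(=O)C(=C)[C@H]1[C@H](O)/C=C(/CO[Si](C)(C)C(C)(C)C)C#C[C@](C)(O)C(=O)C[C@H]1O | intermediate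
15 | (1S,4E,6R,7R,8R)-15-(tert-butyldimethylsilyloxy)-1,8-dihydroxy-10-oxo-14(10→1)-abeo-germacra-4,11(13)-dien-2-yn-6,12-olide | C=C1C(=O)O[C@@H]2/C=C(/CO[Si](C)(C)C(C)(C)C)C#C[C@](C)(O)C(=O)C[C@@H](O)[C@@H]12 | intermediate
16 | 2-methylpropanoyl chloride | CC(C)C(Cl)=O | starting material
17 | (1S,4E,6R,7R,8R)-15-(tert-butyldimethylsilyloxy)-1-hydroxy-8-(2-methylpropanoyloxy)-10-oxo-14(10→1)-abeo-germacra-4,11(13)-dien-2-yn-6,12-olide | C=C1C(=O)O[C@@H]2/C=C(/CO[Si](C)(C)C(C)(C)C)C#C[C@](C)(O)C(=O)C[C@@H](OC(=O)C(C)C)[C@@H]12 | intermediate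
18 | (4Z,6R,7R,8R,10S)-15-(tert-butyldimethylsilyloxy)-8-(2-methylpropanoyloxy)-1-oxo-3,10-epoxygermacra-2,4,11(13)-trien-6,12-olide | C=C1C(=O)O[C@@H]2/C=C(/CO[Si](C)(C)C(C)(C)C)C3=CC(=O)[C@](C)(C[C@@H](OC(=O)C(C)C)[C@@H]12)O3 | intermediate
19 | (4Z,6R,7R,8R,10S)-15-hydroxy-8-(2-methylpropanoyloxy)-1-oxo-3,10-epoxygermacra-2,4,11(13)-trien-6,12-olide (CNP0176924.2) | C=C1C(=O)O[C@@H]2/C=C(/CO)C3=CC(=O)[C@](C)(C[C@@H](OC(=O)C(C)C)[C@@H]12)O3 | target

## Step count and risks

Total: 11 steps. Longest linear sequence: 9 steps (1, 2, 3, 6, 7, 8, 9, 10, 11); steps 4 and 5 are a two-step side branch.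

Most likely to fail:

Step 3 (the new alkynylation). Ee, the sense of induction (the antipodal ligand is used if it is opposite) and methyl transfer from Me2Zn are all untested on a dialkyl 1,2-diketone. The fallback uses known chemistry, sets out from 4 and returns at 6. Enyne 4 is added to methyl pyruvate under an established asymmetric alkynylation of α-keto esters (Zn(OTf)2, Et3N, chiral β-amino alcohol ligand) to give methyl (2S,5E)-5-[(tert-butyldimethylsilyloxy)methyl]-2,7-dihydroxy-2-methylhept-5-en-3-ynoate F1. MeNH(OMe)·HCl/i-PrMgCl converts this into (2S,5E)-5-[(tert-butyldimethylsilyloxy)methyl]-2,7-dihydroxy-N-methoxy-N,2-dimethylhept-5-en-3-ynamide F2, and MeMgBr then gives 6.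

Step 8 (macrocyclisation). Risks are oligomerisation, the wrong C6/C7 diastereomer, and lactonisation through O8 instead of O6. The fallback sets out from 13 and returns at 17, so step 9 is skipped. 13 is first acylated (16, pyridine) to methyl (2Z,4R,7S,10E)-2-(bromomethyl)-10-[(tert-butyldimethylsilyloxy)methyl]-7-hydroxy-7-methyl-4-(2-methylpropanoyloxy)-6,12-dioxododeca-2,10-dien-8-ynoate F3. An indium-mediated Barbier cyclisation (In, THF/aq. NH4Cl, high dilution), expected to give the syn adduct, leads to methyl 2-[(1S,2S,3E,7S,10R)-4-[(tert-butyldimethylsilyloxy)methyl]-2,7-dihydroxy-7-methyl-10-(2-methylpropanoyloxy)-8-oxocyclodec-3-en-5-yn-1-yl]prop-2-enoate F4 (the C6 epimer). Me3SnOH cleaves only the methyl ester to 2-[(1S,2S,3E,7S,10R)-4-[(tert-butyldimethylsilyloxy)methyl]-2,7-dihydroxy-7-methyl-10-(2-methylpropanoyloxy)-8-oxocyclodec-3-en-5-yn-1-yl]prop-2-enoic acid F5. A Mitsunobu lactonisation (PPh3, DIAD) then closes the lactone with inversion at C6 to give 17.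

Step 10 (transannular cyclisation/1,2-shift). The reaction is established for acyclic and carbocyclic 2-hydroxy-2-alkynyl ketones but not in a strained macrocycle, where ionisation of the tertiary propargylic alcohol could compete. The fallback sets out from 17 and returns at 18. N-Iodosuccinimide (CH2Cl2, 23 °C) triggers the same oxygen cyclisation and 1,2-methyl shift through an iodonium ion without a metal, giving (4Z,6R,7R,8R,10S)-15-(tert-butyldimethylsilyloxy)-2-iodo-8-(2-methylpropanoyloxy)-1-oxo-3,10-epoxygermacra-2,4,11(13)-trien-6,12-olide F6. Pd(OAc)2/PPh3-catalysed formate reduction (HCO2H, Et3N) then removes the iodine to give 18.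

## Further compounds

F1 | step 3 | methyl (2S,5E)-5-[(tert-butyldimethylsilyloxy)methyl]-2,7-dihydroxy-2-methylhept-5-en-3-ynoate | COC(=O)[C@@](C)(O)C#C/C(CO[Si](C)(C)C(C)(C)C)=C\CO
F2 | step 3 | (2S,5E)-5-[(tert-butyldimethylsilyloxy)methyl]-2,7-dihydroxy-N-methoxy-N,2-dimethylhept-5-en-3-ynamide | CON(C)C(=O)[C@@](C)(O)C#C/C(CO[Si](C)(C)C(C)(C)C)=C\CO
F3 | step 8 | methyl (2Z,4R,7S,10E)-2-(bromomethyl)-10-[(tert-butyldimethylsilyloxy)methyl]-7-hydroxy-7-methyl-4-(2-methylpropanoyloxy)-6,12-dioxododeca-2,10-dien-8-ynoate | COC(=O)/C(CBr)=C/[C@H](OC(=O)C(C)C)CC(=O)[C@@](C)(O)C#C/C(CO[Si](C)(C)C(C)(C)C)=C\C=O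
F4 | step 8 | methyl 2-[(1S,2S,3E,7S,10R)-4-[(tert-butyldimethylsilyloxy)methyl]-2,7-dihydroxy-7-methyl-10-(2-methylpropanoyloxy)-8-oxocyclodec-3-en-5-yn-1-yl]prop-2-enoate | COC(=O)C(=C)[C@H]1[C@@H](O)/C=C(/CO[Si](C)(C)C(C)(C)C)C#C[C@](C)(O)C(=O)C[C@H]1OC(=O)C(C)C
F5 | step 8 | 2-[(1S,2S,3E,7S,10R)-4-[(tert-butyldimethylsilyloxy)methyl]-2,7-dihydroxy-7-methyl-10-(2-methylpropanoyloxy)-8-oxocyclodec-3-en-5-yn-1-yl]prop-2-enoic acid | OC(=O)C(=C)[C@H]1[C@@H](O)/C=C(/CO[Si](C)(C)C(C)(C)C)C#C[C@](C)(O)C(=O)C[C@H]1OC(=O)C(C)C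
F6 | step 10 | (4Z,6R,7R,8R,10S)-15-(tert-butyldimethylsilyloxy)-2-iodo-8-(2-methylpropanoyloxy)-1-oxo-3,10-epoxygermacra-2,4,11(13)-trien-6,12-olide | C=C1C(=O)O[C@@H]2/C=C(/CO[Si](C)(C)C(C)(C)C)C3=C(I)C(=O)[C@](C)(C[C@@H](OC(=O)C(C)C)[C@@H]12)O3
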